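The cyclohexene ring is closed by ring-closing metathesis that joins C4 to C5. In the acyclic 1,4,7-trien-3-ol precursor the (E)-trisubstituted enoate C1=C2 holds the C3 vinyl carbinol and the C6 allyl arm cis, so the two vinyl termini meet and give a cyclohexa-1,4-dien-3-ol whose only electron-rich double bond is C4=C5. The C3 carbinol, set by catalytic asymmetric vinylation, then relays C4 and C5: hydroxyl-directed epoxidation, Mitsunobu inversion at C3 that installs the 6-methylheptanoate, and anti opening at C5 by acetate give the all-trans C3/C4/C5 pattern with three different esters.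

Key step: step 4

Remark on the chemistry: ring atoms are numbered as in the acid name (C1 carries the carboxyl, C1=C2, C3 the 6-methylheptanoate, C4 the tiglate, C5 the acetate, C6 is the CH2 group); the target is the (3R,4R,5S) isomer, in which the three ring oxygens are all trans.

Step 1
Reactants: 1 (tert-butoxycarbonylmethylene)triphenylphosphorane; 2 allyl bromide
Product: 4 tert-butyl 2-(triphenyl-λ5-phosphanylidene)pent-4-enoate, via phosphonium bromide 3 (not isolated)
Conditions: CH2Cl2, 40 °C; then aq. NaOH, 0 °C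
Reagents that add atoms: allyl bromide, C=CCBr
Why: C-alkylation of the ester-stabilised ylide by the reactive allylic bromide gives the phosphonium salt, which NaOH deprotonates to the α-allyl ylide (ylide alkylation and re-formation, no stereocentre involved).

Step 2
Reactants: 4 tert-butyl 2-(triphenyl-λ5-phosphanylidene)pent-4-enoate; 5 2,2-dimethoxyacetaldehyde
Product: 7 tert-butyl (2E)-4-oxo-2-(prop-2-en-1-yl)but-2-enoate, via acetal enoate 6 (not isolated)
Conditions: CH2Cl2, 40 °C; then 1 M HCl, THF, 20 °C
Reagents that add atoms: 2,2-dimethoxyacetaldehyde, COC(OC)C=O; water, O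
Why: Wittig olefination with an α-branched ester-stabilised ylide should give the (E)-trisubstituted enoate, in which the former aldehyde carbon is cis to the allyl arm, and dilute acid then hydrolyses the dimethyl acetal to the aldehyde while the tert-butyl ester survives.

Step 3
Reactants: 7 tert-butyl (2E)-4-oxo-2-(prop-2-en-1-yl)but-2-enoate; 8 vinylmagnesium bromide
Product: 10 tert-butyl (2E,4R)-4-hydroxy-2-(prop-2-en-1-yl)hexa-2,5-dienoate, via divinylzinc 9 (not isolated)
Conditions: 8, ZnCl2, Et2O, 0 °C, then 1,4-dioxane and filtration to give (CH2=CH)2Zn; (2R)-(+)-3-exo-(dimethylamino)isoborneol (10 mol%), toluene, −30 °C, slow addition of 7; aq. NH4Cl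
Reagents that add atoms: vinylmagnesium bromide, C=C[Mg]Br (delivered as divinylzinc, C=C[Zn]C=C)
Why: Amino-alcohol-catalysed enantioselective 1,2-addition of a vinylzinc reagent to the aldehyde, in which the (2R)-(+)-ligand (mirror image of the ligand that delivers to the Si face) should direct the vinyl group to the Re face and give the 4R carbinol, while the ester and the conjugated double bond are not attacked by the organozinc.

Step 4
Reactants: 10 tert-butyl (2E,4R)-4-hydroxy-2-(prop-2-en-1-yl)hexa-2,5-dienoate
Product: 11 tert-butyl (3R)-3-hydroxycyclohexa-1,4-diene-1-carboxylate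
Conditions: second-generation Grubbs catalyst RuCl2(=CHPh)(PCy3)(H2IMes) (3 mol%), 1,4-benzoquinone (10 mol%), CH2Cl2 (0.005 M), 40 °C
Reagents that add atoms: none
Why: Olefin metathesis through metallacyclobutanes: the ruthenium benzylidene exchanges with one terminal vinyl group, the new alkylidene undergoes intramolecular [2+2] cycloaddition with the other vinyl group, and cycloreversion expels ethene and forms the C4=C5 bond. The closest known reaction type is ring-closing metathesis of 1,4,7-trien-3-ols to cyclohexa-1,4-dien-3-ols. The six-membered carbocycle is closed between two monosubstituted alkene termini, C4 and C5 becoming the carbons of a cis ring alkene, and the (E)-enoate C1=C2 acts as a rigid cis spacer that places C3 and C6 on the same side. No stereocentre is created; the C3 carbinol is untouched and becomes the only control element for C4 and C5 in steps 5 to 7. The step needs chemoselectivity for the two vinyl groups over the trisubstituted, electron-poor C1=C2 bond (secured by its substitution and conjugation), ring closure over oligomerisation (high dilution), and no hydride-induced double-bond migration or dehydration to tert-butyl benzoate (benzoquinone additive, neutral medium, and the ester on C1, which disfavours a cyclohexadienyl cation).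

Step 5
Reactants: 11 tert-butyl (3R)-3-hydroxycyclohexa-1,4-diene-1-carboxylate; 12 3-chloroperoxybenzoic acid
Product: 13 tert-butyl (3S,4S,5R)-4,5-epoxy-3-hydroxycyclohex-1-ene-1-carboxylate (epoxide cis to the hydroxyl)
Conditions: 12, NaHCO3, CH2Cl2, 0 °C
Reagents that add atoms: 3-chloroperoxybenzoic acid, O=C(OO)c1cccc(Cl)c1
Why: Hydroxyl-directed peracid epoxidation (Henbest effect), in which hydrogen bonding of the peracid to the C3 hydroxyl should deliver oxygen to the syn face of the electron-rich C4=C5 bond while the conjugated C1=C2 bond stays inert, so that C4 and C5 are set cis to the C3 oxygen.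

Step 6
Reactants: 13 tert-butyl (3S,4S,5R)-4,5-epoxy-3-hydroxycyclohex-1-ene-1-carboxylate; 14 6-methylheptanoic acid
Product: 15 tert-butyl (3R,4R,5R)-4,5-epoxy-3-[(6-methylheptanoyl)oxy]cyclohex-1-ene-1-carboxylate (ester trans to the epoxide)
Conditions: PPh3, diisopropyl azodicarboxylate, toluene, 0 °C → 20 °C
Reagents that add atoms: 6-methylheptanoic acid, CC(C)CCCCC(=O)O
Why: Mitsunobu esterification, in which the C3 alkoxyphosphonium ion is displaced by the carboxylate in an SN2 reaction with inversion, the cis epoxide being unable to participate and leaving the opposite face open, so that the ester ends up trans to the epoxide.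

Step 7
Reactants: 15 tert-butyl (3R,4R,5R)-4,5-epoxy-3-[(6-methylheptanoyl)oxy]cyclohex-1-ene-1-carboxylate; 16 acetic acid
Product: 17 tert-butyl (3R,4R,5S)-5-(acetyloxy)-4-hydroxy-3-[(6-methylheptanoyl)oxy]cyclohex-1-ene-1-carboxylate
Conditions: AcOH (5 equiv), n-Bu4NOAc (0.3 equiv), toluene, 60 °C
Reagents that add atoms: acetic acid, CC(=O)O
Why: Carboxylate-catalysed addition of a carboxylic acid to an epoxide (SN2 ring opening), in which acetate should attack C5, the carbon remote from the inductively deactivating and face-shielding C3 acyloxy group, with inversion, placing the acetate trans to the liberated C4 hydroxyl, which itself stays trans to the C3 ester.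

Step 8
Reactants: 17 tert-butyl (3R,4R,5S)-5-(acetyloxy)-4-hydroxy-3-[(6-methylheptanoyl)oxy]cyclohex-1-ene-1-carboxylate; 18 tigloyl chloride
Product: 19 tert-butyl (3R,4R,5S)-5-(acetyloxy)-4-{[(2E)-2-methylbut-2-enoyl]oxy}-3-[(6-methylheptanoyl)oxy]cyclohex-1-ene-1-carboxylate
Conditions: pyridine, DMAP (cat.), CH2Cl2, 0 °C → 20 °C
Reagents that add atoms: tigloyl chloride [(2E)-2-methylbut-2-enoyl chloride], C/C=C(\C)C(=O)Cl
Why: DMAP-catalysed acylation of the last free secondary hydroxyl (C4) by the acid chloride, with no change at any stereocentre and retention of the thermodynamically preferred (E) geometry of the 2-methylbut-2-enoyl group.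

Step 9
Reactants: 19 tert-butyl (3R,4R,5S)-5-(acetyloxy)-4-{[(2E)-2-methylbut-2-enoyl]oxy}-3-[(6-methylheptanoyl)oxy]cyclohex-1-ene-1-carboxylate
Product: 20 (3R,4R,5S)-5-(acetyloxy)-4-{[(2E)-2-methylbut-2-enoyl]oxy}-3-[(6-methylheptanoyl)oxy]cyclohex-1-ene-1-carboxylic acid (CNP0225437.1)
Conditions: CF3CO2H/CH2Cl2 (1:4), 0 °C → 20 °C
Reagents that add atoms: none
Why: Acid-mediated cleavage of the tert-butyl ester by alkyl–oxygen fission with loss of 2-methylpropene frees the carboxylic acid without hydrolysing the three secondary esters, and the allylic C3 ester should not ionise because the conjugated carboxyl group destabilises the allyl cation.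

Compound list
1 | (tert-butoxycarbonylmethylene)triphenylphosphorane | CC(C)(C)OC(=O)C=P(c1ccccc1)(c1ccccc1)c1ccccc1 | starting material
2 | allyl bromide (3-bromoprop-1-ene) | C=CCBr | starting material
3 | [1-(tert-butoxy)-1-oxopent-4-en-2-yl]triphenylphosphonium bromide | C=CCC(C(=O)OC(C)(C)C)[P+](c1ccccc1)(c1ccccc1)c1ccccc1.[Br-] | intermediate
4 | tert-butyl 2-(triphenyl-λ5-phosphanylidene)pent-4-enoate | C=CCC(C(=O)OC(C)(C)C)=P(c1ccccc1)(c1ccccc1)c1ccccc1 | intermediate
5 | 2,2-dimethoxyacetaldehyde | COC(OC)C=O | starting material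
6 | tert-butyl (2E)-4,4-dimethoxy-2-(prop-2-en-1-yl)but-2-enoate | C=CC/C(C(=O)OC(C)(C)C)=C\C(OC)OC | intermediate
7 | tert-butyl (2E)-4-oxo-2-(prop-2-en-1-yl)but-2-enoate | C=CC/C(C(=O)OC(C)(C)C)=C\C=O | intermediate
8 | vinylmagnesium bromide | C=C[Mg]Br | starting material
9 | divinylzinc | C=C[Zn]C=C | intermediate
10 | tert-butyl (2E,4R)-4-hydroxy-2-(prop-2-en-1-yl)hexa-2,5-dienoate | C=CC/C(C(=O)OC(C)(C)C)=C\[C@H](O)C=C | intermediate
11 | tert-butyl (3R)-3-hydroxycyclohexa-1,4-diene-1-carboxylate | CC(C)(C)OC(=O)C1=C[C@H](O)C=CC1 | intermediate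
12 | 3-chloroperoxybenzoic acid | O=C(OO)c1cccc(Cl)c1 | starting material
13 | tert-butyl (3S,4S,5R)-4,5-epoxy-3-hydroxycyclohex-1-ene-1-carboxylate | CC(C)(C)OC(=O)C1=C[C@H](O)[C@@H]2O[C@@H]2C1 | intermediate
14 | 6-methylheptanoic acid | CC(C)CCCCC(=O)O | starting material
15 | tert-butyl (3R,4R,5R)-4,5-epoxy-3-[(6-methylheptanoyl)oxy]cyclohex-1-ene-1-carboxylate | CC(C)(C)OC(=O)C1=C[C@@H](OC(=O)CCCCC(C)C)[C@@H]2O[C@@H]2C1 | intermediate
16 | acetic acid | CC(=O)O | starting material
17 | tert-butyl (3R,4R,5S)-5-(acetyloxy)-4-hydroxy-3-[(6-methylheptanoyl)oxy]cyclohex-1-ene-1-carboxylate | CC(C)(C)OC(=O)C1=C[C@@H](OC(=O)CCCCC(C)C)[C@H](O)[C@@H](OC(C)=O)C1 | intermediate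
18 | tigloyl chloride [(2E)-2-methylbut-2-enoyl chloride] | C/C=C(\C)C(=O)Cl | starting material
19 | tert-butyl (3R,4R,5S)-5-(acetyloxy)-4-{[(2E)-2-methylbut-2-enoyl]oxy}-3-[(6-methylheptanoyl)oxy]cyclohex-1-ene-1-carboxylate | CC(C)(C)OC(=O)C1=C[C@@H](OC(=O)CCCCC(C)C)[C@H](OC(=O)/C(C)=C/C)[C@@H](OC(C)=O)C1 | intermediate
20 | (3R,4R,5S)-5-(acetyloxy)-4-{[(2E)-2-methylbut-2-enoyl]oxy}-3-[(6-methylheptanoyl)oxy]cyclohex-1-ene-1-carboxylic acid | C/C=C(\C)C(=O)O[C@@H]1[C@@H](OC(C)=O)CC(C(=O)O)=C[C@H]1OC(=O)CCCCC(C)C | target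

Total step count: 9. Longest linear sequence: 9 steps (1 → 20).

Steps most likely to fail

Step 7 (acetate opening of 15). The C3 acyloxy group lies anti to the epoxide and may take part in the opening, which would lead into the 3,4-cis series; acyl groups may also migrate between the three neighbouring oxygens, or base may induce elimination towards an aromatic ring. The fallback runs the opening before any ester sits on C3 and moves the Mitsunobu inversion to the end. It sets out from 13: silylation (tert-butyldimethylsilyl chloride, imidazole, DMF) should give tert-butyl (3S,4R,5R)-3-[(tert-butyldimethylsilyl)oxy]-4,5-epoxycyclohex-1-ene-1-carboxylate F1. Acetate opening at C5 (AcOH, n-Bu4NOAc, toluene, 60 °C), where the cis silyl ether cannot participate and its inductive effect disfavours attack at C4, should give tert-butyl (3S,4R,5S)-5-(acetyloxy)-3-[(tert-butyldimethylsilyl)oxy]-4-hydroxycyclohex-1-ene-1-carboxylate F2. Acylation with 18 (pyridine, DMAP) should give the C4 tiglate tert-butyl (3S,4R,5S)-5-(acetyloxy)-3-[(tert-butyldimethylsilyl)oxy]-4-{[(2E)-2-methylbut-2-enoyl]oxy}cyclohex-1-ene-1-carboxylate F3. HF·pyridine should remove the silyl group under non-basic conditions to give tert-butyl (3S,4S,5S)-5-(acetyloxy)-3-hydroxy-4-{[(2E)-2-methylbut-2-enoyl]oxy}cyclohex-1-ene-1-carboxylate F4. Mitsunobu esterification of F4 with 14 (PPh3, diisopropyl azodicarboxylate) inverts C3 and comes back to the route at 19.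

Step 4 (ring-closing metathesis of 10). Ruthenium hydride species may isomerise the free bis-allylic alcohol, or the cyclohexa-1,4-dien-3-ol may lose water to give tert-butyl benzoate during reaction or isolation. The fallback carries the carbinol through the ring closure as a silyl ether. It sets out from 10: tert-butyldimethylsilyl chloride and imidazole should give tert-butyl (2E,4R)-4-[(tert-butyldimethylsilyl)oxy]-2-(prop-2-en-1-yl)hexa-2,5-dienoate F5. Ring-closing metathesis with the same ruthenium catalyst should give tert-butyl (3R)-3-[(tert-butyldimethylsilyl)oxy]cyclohexa-1,4-diene-1-carboxylate F6. HF·pyridine buffered with pyridine in THF sets the alcohol free, and the route is rejoined at 11.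

Step 3 (asymmetric vinylation of 7). Uncatalysed addition of divinylzinc to the very electrophilic enal, or residual magnesium salts, may erode the enantiomeric purity. The fallback replaces asymmetric addition by resolution. It sets out from 7: addition of 8 (THF, −78 °C) should give racemic tert-butyl (2E)-4-hydroxy-2-(prop-2-en-1-yl)hexa-2,5-dienoate F7. Sharpless kinetic resolution (Ti(OiPr)4, D-(−)-diisopropyl tartrate, tert-butyl hydroperoxide, 4 Å molecular sieves, CH2Cl2, −20 °C) should epoxidise the vinyl group of the 4S enantiomer to tert-butyl (2E,4R)-4-hydroxy-4-[(2S)-oxiran-2-yl]-2-(prop-2-en-1-yl)but-2-enoate F8 and leave the 4R alcohol, at which the route is rejoined (10).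

Further compounds
F1 | step 7 | tert-butyl (3S,4R,5R)-3-[(tert-butyldimethylsilyl)oxy]-4,5-epoxycyclohex-1-ene-1-carboxylate | CC(C)(C)OC(=O)C1=C[C@H](O[Si](C)(C)C(C)(C)C)[C@@H]2O[C@@H]2C1
F2 | step 7 | tert-butyl (3S,4R,5S)-5-(acetyloxy)-3-[(tert-butyldimethylsilyl)oxy]-4-hydroxycyclohex-1-ene-1-carboxylate | CC(C)(C)OC(=O)C1=C[C@H](O[Si](C)(C)C(C)(C)C)[C@H](O)[C@@H](OC(C)=O)C1
F3 | step 7 | tert-butyl (3S,4R,5S)-5-(acetyloxy)-3-[(tert-butyldimethylsilyl)oxy]-4-{[(2E)-2-methylbut-2-enoyl]oxy}cyclohex-1-ene-1-carboxylate | CC(C)(C)OC(=O)C1=C[C@H](O[Si](C)(C)C(C)(C)C)[C@H](OC(=O)/C(C)=C/C)[C@@H](OC(C)=O)C1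
F4 | step 7 | tert-butyl (3S,4S,5S)-5-(acetyloxy)-3-hydroxy-4-{[(2E)-2-methylbut-2-enoyl]oxy}cyclohex-1-ene-1-carboxylate | CC(C)(C)OC(=O)C1=C[C@H](O)[C@H](OC(=O)/C(C)=C/C)[C@@H](OC(C)=O)C1
F5 | step 4 | tert-butyl (2E,4R)-4-[(tert-butyldimethylsilyl)oxy]-2-(prop-2-en-1-yl)hexa-2,5-dienoate | C=CC/C(C(=O)OC(C)(C)C)=C\[C@H](O[Si](C)(C)C(C)(C)C)C=C
F6 | step 4 | tert-butyl (3R)-3-[(tert-butyldimethylsilyl)oxy]cyclohexa-1,4-diene-1-carboxylate | CC(C)(C)OC(=O)C1=C[C@H](O[Si](C)(C)C(C)(C)C)C=CC1
F7 | step 3 | tert-butyl (2E)-4-hydroxy-2-(prop-2-en-1-yl)hexa-2,5-dienoate (racemic) | C=CC/C(C(=O)OC(C)(C)C)=C\C(O)C=C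
F8 | step 3 | tert-butyl (2E,4R)-4-hydroxy-4-[(2S)-oxiran-2-yl]-2-(prop-2-en-1-yl)but-2-enoate | C=CC/C(C(=O)OC(C)(C)C)=C\[C@@H](O)[C@@H]1CO1
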